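**Strategy.** The benzenoid ring of the coumarin (C4a, C5–C8, C8a) carries oxygen on C7 and C8a, meta to each other across methyl-bearing C8. It also has a methyl on C6, the (S)-2-hydroxypropyl chain on C5, and, before the lactone is annulated, a lone CH at C4a. This pattern is what a vinylketene–ynol ether benzannulation produces, so the ring is cut at C8–C8a, C6–C7 and C4a–C8a. One heating step merges 1-(triisopropylsiloxy)propyne with a 2-methyl-3-alkylcyclobutenone that already holds the silyl-protected (S)-carbinol. The product is a phenol with two differentiated oxygens and one free ortho CH. Formylation there, Knoevenagel lactonisation with an (R)-dihydropyranonylacetate and desilylation complete the target.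

Key step: step 6

**Remarks on the chemistry**
- Assumption: the target is taken as drawn, (S) at the side-chain carbinol and (R) at C2 of the dihydropyranone. Both centres come from the chiral pool, and no C–O bond at either centre is ever broken.
- The cyclobutenone methyl must sit on olefinic C2. A ketene/ynol ether [2+2] joins the alkyne β-carbon to the ketene carbonyl carbon, so the methyl has to come from the alkyne (1-ethoxypropyne plus parent ketene).
- Methylketene plus ethoxyacetylene would place the methyl on sp3 C4. After addition and hydrolysis this gives a 4-methylcyclobutenone, and hence an arene with methyl on C4a and hydrogen on C6.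
- A 2-silyloxypropyl lithium or magnesium reagent loses silanolate by β-elimination. The chain is therefore delivered as the β-lithio alkoxide, from which only Li2O could leave, and is silylated afterwards.
- The hydroxyl must be masked before step 6. A free OH would add to the ketene intermediates.

**Step 1**
Reactants: 1 ethoxyacetylene
Product: 3 1-ethoxyprop-1-yne, via lithium ethoxyacetylide 2 (not isolated)
Conditions: n-BuLi (1.05 equiv), THF, −78 °C; MeI (1.2 equiv), DMPU, −78 °C → rt; fractional distillation
Reagents that add atoms: iodomethane, CI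
Why: Acetylide alkylation, in which the terminal ynol ether is cleanly lithiated and the acetylide is C-methylated by SN2 attack on methyl iodide, with DMPU raising its nucleophilicity.

**Step 2**
Reactants: 3 1-ethoxyprop-1-yne; 4 acetone
Product: 6 3-ethoxy-2-methylcyclobut-2-en-1-one, via ketene 5 (not isolated)
Conditions: acetone vapour, hot-wire ketene generator (ca. 700 °C); ketene stream into 3, CH2Cl2, 0 °C → rt
Reagents that add atoms: none
Why: Thermal ketene–ynol ether [2+2] cycloaddition, in which the oxygen-activated, methyl-bearing alkyne carbon attacks the ketene carbonyl carbon, so methyl ends on olefinic C2 and ethoxy on C3 as one regioisomer.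

**Step 3**
Reactants: 7 (S)-propylene oxide; 6 3-ethoxy-2-methylcyclobut-2-en-1-one
Product: 10 (S)-3-(2-hydroxypropyl)-2-methylcyclobut-2-en-1-one, via β-lithio alkoxide 8 (not isolated), via tertiary carbinol 9 (not isolated)
Conditions: 7, lithium 4,4'-di-tert-butylbiphenylide (LiDBB, 2.0 equiv, stock solution), THF, −78 °C; 6 (0.8 equiv), THF, −78 °C; 1 M HCl, 0 °C → rt
Reagents that add atoms: water, O
Why: Reductive lithiation of an alkyl epoxide cleaves the less substituted C–O bond and leaves the stereogenic C–O bond intact, the resulting primary β-lithio alkoxide persists at −78 °C because only Li2O could be expelled, and its 1,2-addition to the vinylogous ester followed by acid hydrolysis with carbonyl transposition (Stork–Danheiser sequence, standard for 3-alkoxycyclobutenones) installs the chain on C3 with the (S)-centre of 7 retained.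

**Step 4**
Reactants: 10 (S)-3-(2-hydroxypropyl)-2-methylcyclobut-2-en-1-one
Product: 11 (S)-3-[2-(tert-butyldimethylsilyloxy)propyl]-2-methylcyclobut-2-en-1-one
Conditions: TBSCl, imidazole, DMF, 0 °C → rt
Reagents that add atoms: tert-butyldimethylsilyl chloride, CC(C)(C)[Si](C)(C)Cl
Why: Standard imidazole-promoted silylation of a secondary alcohol, needed because a free hydroxyl would lactonise onto the ketene intermediates of step 6, and the stereocentre is not touched.

**Step 5**
Reactants: 12 propyne
Product: 15 1-(triisopropylsiloxy)prop-1-yne, via 1-propynyllithium 13 (not isolated), via lithium propynolate 14 (not isolated)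
Conditions: n-BuLi, THF, −78 °C; t-BuOOLi [t-BuOOH + LiN(SiMe3)2, THF, −78 °C], −78 → 0 °C; TIPSOTf, −78 → 0 °C
Reagents that add atoms: tert-butyl hydroperoxide, CC(C)(C)OO; triisopropylsilyl triflate, CC(C)[Si](C(C)C)(C(C)C)OS(=O)(=O)C(F)(F)F
Why: Electrophilic oxygenation of the lithium acetylide by lithium tert-butyl peroxide gives the ynolate, and the hard, bulky silyl triflate traps it on oxygen, a known one-flask entry to triisopropylsilyl ynol ethers.

**Step 6**
Reactants: 11 (S)-3-[2-(tert-butyldimethylsilyloxy)propyl]-2-methylcyclobut-2-en-1-one; 15 1-(triisopropylsiloxy)prop-1-yne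
Product: 20 (S)-5-[2-(tert-butyldimethylsilyloxy)propyl]-2,4-dimethyl-3-(triisopropylsiloxy)phenol, via vinylketene 16 (not isolated), via 4-vinylcyclobutenone 17 (not isolated), via dienylketene 18 (not isolated), via cyclohexadienone 19 (not isolated)
Conditions: 15 (1.5 equiv), toluene (0.5 M), argon, sealed tube, 80 → 110 °C
Reagents that add atoms: none
Why: Thermal conrotatory 4π opening of the strained ring of 11 (C1–C4 bond) releases vinylketene 16, whose ketene C=C undergoes [2+2] cycloaddition with 15 to give 17, forming C8–C8a and C6–C7. Reversible 4π opening of 17 gives dienylketene 18, and the isomer with ketene and vinyl termini cis closes by disrotatory 6π electrocyclisation (C4a–C8a, six-membered carbocycle) to dienone 19, which tautomerises irreversibly to phenol 20; this is the Danheiser benzannulation in its siloxyalkyne version, a known reaction of alkyl-substituted cyclobutenones. The one selectivity required is the orientation of the [2+2] step: oxygen donation makes the methyl-bearing alkyne carbon the nucleophile, so it bonds to the electrophilic ketene carbonyl carbon, placing methyl on C8 and OTIPS on C7 and leaving the ketene oxygen as the free C8a hydroxyl. The cyclobutenone fixes the rest, since its C2 methyl becomes the C6 methyl, its C3 chain ends on C5 and its CH2 becomes the lone aromatic CH at C4a. No lasting stereocentre is created (the quaternary carbon of 17 is erased on ring opening), and the (S)-silyl ether is remote from every reacting centre and inert to neutral heating. An excess of 15 at moderate concentration should limit capture of 16 by the phenol being formed.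

**Step 7**
Reactants: 20 (S)-5-[2-(tert-butyldimethylsilyloxy)propyl]-2,4-dimethyl-3-(triisopropylsiloxy)phenol
Product: 21 6-[(S)-2-(tert-butyldimethylsilyloxy)propyl]-2-hydroxy-3,5-dimethyl-4-(triisopropylsiloxy)benzaldehyde
Conditions: MgCl2 (anhydrous, 2 equiv), Et3N (4 equiv), (CH2O)n (6 equiv), THF, reflux; 1 M HCl work-up
Reagents that add atoms: paraformaldehyde (as formaldehyde), C=O
Why: Casnati–Skattebøl ortho-formylation, in which the magnesium phenoxide delivers formaldehyde to the ortho carbon through a chelate and a second formaldehyde oxidises the benzylic alkoxide by hydride transfer, with C4a the only unsubstituted ring carbon and both silyl ethers stable to the weakly basic medium.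

**Step 8**
Reactants: 22 methyl (R)-3-hydroxybutanoate
Product: 23 methyl (R)-3-(tert-butyldimethylsilyloxy)butanoate
Conditions: TBSCl, imidazole, DMF, rt
Reagents that add atoms: tert-butyldimethylsilyl chloride, CC(C)(C)[Si](C)(C)Cl
Why: Standard silylation that prevents alkoxide formation and retro-aldol cleavage in the following Claisen step, with the (R)-centre of the chiral-pool ester retained.

**Step 9**
Reactants: 24 methyl acetoacetate; 23 methyl (R)-3-(tert-butyldimethylsilyloxy)butanoate
Product: 26 methyl (R)-7-(tert-butyldimethylsilyloxy)-3,5-dioxooctanoate, via acetoacetate dianion 25 (not isolated)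
Conditions: 24 (2.2 equiv), lithium diisopropylamide (LDA, 4.5 equiv), THF, 0 °C; 23, −78 → 0 °C; 1 M HCl quench
Reagents that add atoms: none
Why: Claisen-type γ-acylation of the acetoacetate dianion, which attacks the ester carbonyl through its more nucleophilic terminal carbon while excess dianion absorbs the acidic proton of the product, and the (R)-centre is not involved.

**Step 10**
Reactants: 26 methyl (R)-7-(tert-butyldimethylsilyloxy)-3,5-dioxooctanoate
Product: 28 methyl 2-[(2R)-2-methyl-4-oxo-3,4-dihydro-2H-pyran-6-yl]acetate, via hydroxy diketo ester 27 (not isolated)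
Conditions: TFA–H2O (9:1), CH2Cl2, 0 °C → rt
Reagents that add atoms: none
Why: Acid removes the silyl group, and the freed C7 hydroxyl adds to the C3 ketone (six-membered hemiketal) and loses water, the usual cyclodehydration of δ-hydroxy-β-diketones to 2,3-dihydro-4H-pyran-4-ones, without breaking the C–O bond at the (R)-centre.

**Step 11**
Reactants: 21 6-[(S)-2-(tert-butyldimethylsilyloxy)propyl]-2-hydroxy-3,5-dimethyl-4-(triisopropylsiloxy)benzaldehyde; 28 methyl 2-[(2R)-2-methyl-4-oxo-3,4-dihydro-2H-pyran-6-yl]acetate
Product: 30 5-[(S)-2-(tert-butyldimethylsilyloxy)propyl]-6,8-dimethyl-3-[(2R)-2-methyl-4-oxo-3,4-dihydro-2H-pyran-6-yl]-7-(triisopropylsiloxy)-2H-chromen-2-one, via benzylidene ester 29 (not isolated)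
Conditions: piperidine (0.2 equiv), AcOH (0.2 equiv), 4 Å molecular sieves, toluene, 70 °C
Reagents that add atoms: none
Why: Knoevenagel condensation followed by lactonisation (classical coumarin synthesis), in which the exocyclic CH2 of 28, flanked by the ester and the vinylogous ester, is the most acidic site and irreversible closure of the phenol onto the ester funnels the reversible aldol manifold to the 3-substituted coumarin under a buffered medium mild enough to spare the (R)-centre.

**Step 12**
Reactants: 30 the bis-silylated coumarin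
Product: 31 7-hydroxy-5-[(S)-2-hydroxypropyl]-6,8-dimethyl-3-[(2R)-2-methyl-4-oxo-3,4-dihydro-2H-pyran-6-yl]-2H-chromen-2-one (target)
Conditions: HF·pyridine (excess), THF, polyethylene vessel, 0 °C → rt
Reagents that add atoms: none
Why: Fluoride-driven desilylation under mildly acidic conditions cleaves the secondary TBS ether and the aryl TIPS ether (a good leaving group as a 7-oxycoumarin) and avoids the basic medium that could open the dihydropyranone by retro-oxa-Michael reaction, so both stereocentres are preserved.

**Compound list**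
1 | ethoxyacetylene | CCOC#C | starting material
2 | lithium ethoxyacetylide | CCOC#C[Li] | intermediate
3 | 1-ethoxyprop-1-yne | CCOC#CC | intermediate
4 | acetone | CC(C)=O | starting material
5 | ketene | C=C=O | intermediate
6 | 3-ethoxy-2-methylcyclobut-2-en-1-one | CCOC1=C(C)C(=O)C1 | intermediate
7 | (S)-propylene oxide | C[C@H]1CO1 | starting material
8 | lithium (S)-1-lithiopropan-2-olate | [Li]C[C@H](C)O[Li] | intermediate
9 | 3-ethoxy-1-[(S)-2-hydroxypropyl]-2-methylcyclobut-2-en-1-ol (C1 epimers, formed as the dilithium alkoxide) | CCOC1=C(C)C(O)(C[C@H](C)O)C1 | intermediate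
10 | (S)-3-(2-hydroxypropyl)-2-methylcyclobut-2-en-1-one | O=C1CC(C[C@H](C)O)=C1C | intermediate
11 | (S)-3-[2-(tert-butyldimethylsilyloxy)propyl]-2-methylcyclobut-2-en-1-one | O=C1CC(C[C@H](C)O[Si](C)(C)C(C)(C)C)=C1C | intermediate
12 | propyne | CC#C | starting material
13 | 1-propynyllithium | CC#C[Li] | intermediate
14 | lithium propynolate | CC#CO[Li] | intermediate
15 | 1-(triisopropylsiloxy)prop-1-yne | CC#CO[Si](C(C)C)(C(C)C)C(C)C | intermediate
16 | (5S)-5-(tert-butyldimethylsilyloxy)-2-methyl-3-methylidenehex-1-en-1-one (vinylketene) | O=C=C(C)C(=C)C[C@H](C)O[Si](C)(C)C(C)(C)C | intermediate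
17 | 4-[(4S)-4-(tert-butyldimethylsilyloxy)pent-1-en-2-yl]-2,4-dimethyl-3-(triisopropylsiloxy)cyclobut-2-en-1-one (C4 epimers) | O=C1C(C)=C(O[Si](C(C)C)(C(C)C)C(C)C)C1(C)C(=C)C[C@H](C)O[Si](C)(C)C(C)(C)C | intermediate
18 | (3E,7S)-7-(tert-butyldimethylsilyloxy)-2,4-dimethyl-5-methylidene-3-(triisopropylsiloxy)octa-1,3-dien-1-one (ketene and vinyl termini cis) | O=C=C(C)/C(O[Si](C(C)C)(C(C)C)C(C)C)=C(/C)C(=C)C[C@H](C)O[Si](C)(C)C(C)(C)C | intermediate
19 | (S)-5-[2-(tert-butyldimethylsilyloxy)propyl]-2,4-dimethyl-3-(triisopropylsiloxy)cyclohexa-2,4-dien-1-one | O=C1CC(C[C@H](C)O[Si](C)(C)C(C)(C)C)=C(C)C(O[Si](C(C)C)(C(C)C)C(C)C)=C1C | intermediate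
20 | (S)-5-[2-(tert-butyldimethylsilyloxy)propyl]-2,4-dimethyl-3-(triisopropylsiloxy)phenol | Cc1c(O)cc(C[C@H](C)O[Si](C)(C)C(C)(C)C)c(C)c1O[Si](C(C)C)(C(C)C)C(C)C | intermediate
21 | 6-[(S)-2-(tert-butyldimethylsilyloxy)propyl]-2-hydroxy-3,5-dimethyl-4-(triisopropylsiloxy)benzaldehyde | Cc1c(O)c(C=O)c(C[C@H](C)O[Si](C)(C)C(C)(C)C)c(C)c1O[Si](C(C)C)(C(C)C)C(C)C | intermediate
22 | methyl (R)-3-hydroxybutanoate | C[C@@H](O)CC(=O)OC | starting material
23 | methyl (R)-3-(tert-butyldimethylsilyloxy)butanoate | C[C@@H](O[Si](C)(C)C(C)(C)C)CC(=O)OC | intermediate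
24 | methyl acetoacetate | CC(=O)CC(=O)OC | starting material
25 | dilithium dianion of methyl acetoacetate | C=C(O[Li])C=C(OC)O[Li] | intermediate
26 | methyl (R)-7-(tert-butyldimethylsilyloxy)-3,5-dioxooctanoate | C[C@@H](O[Si](C)(C)C(C)(C)C)CC(=O)CC(=O)CC(=O)OC | intermediate
27 | methyl (R)-7-hydroxy-3,5-dioxooctanoate | C[C@@H](O)CC(=O)CC(=O)CC(=O)OC | intermediate
28 | methyl 2-[(2R)-2-methyl-4-oxo-3,4-dihydro-2H-pyran-6-yl]acetate | COC(=O)CC1=CC(=O)C[C@@H](C)O1 | intermediate
29 | methyl 3-{6-[(S)-2-(tert-butyldimethylsilyloxy)propyl]-2-hydroxy-3,5-dimethyl-4-(triisopropylsiloxy)phenyl}-2-[(2R)-2-methyl-4-oxo-3,4-dihydro-2H-pyran-6-yl]prop-2-enoate | COC(=O)C(=Cc1c(O)c(C)c(O[Si](C(C)C)(C(C)C)C(C)C)c(C)c1C[C@H](C)O[Si](C)(C)C(C)(C)C)C1=CC(=O)C[C@@H](C)O1 | intermediate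
30 | 5-[(S)-2-(tert-butyldimethylsilyloxy)propyl]-6,8-dimethyl-3-[(2R)-2-methyl-4-oxo-3,4-dihydro-2H-pyran-6-yl]-7-(triisopropylsiloxy)-2H-chromen-2-one | Cc1c(O[Si](C(C)C)(C(C)C)C(C)C)c(C)c2oc(=O)c(C3=CC(=O)C[C@@H](C)O3)cc2c1C[C@H](C)O[Si](C)(C)C(C)(C)C | intermediate
31 | 7-hydroxy-5-[(S)-2-hydroxypropyl]-6,8-dimethyl-3-[(2R)-2-methyl-4-oxo-3,4-dihydro-2H-pyran-6-yl]-2H-chromen-2-one | Cc1c(O)c(C)c2oc(=O)c(C3=CC(=O)C[C@@H](C)O3)cc2c1C[C@H](C)O | target

**Step count.** Total: 12 steps. Longest linear sequence: 8 steps (1, 2, 3, 4, 6, 7, 11, 12) from ethoxyacetylene. Step 5 and steps 8–10 are convergent branches.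

**Steps most likely to fail**

**Step 6.**
- Risk: opening of the fully substituted enone may need temperatures at which the siloxyalkyne isomerises by O-to-C silyl shift. The vinylketene may also be drained by addition of the newly formed phenol or by self-reaction.
- Fallback: it sets out from 11, rejoins at 16, and separates ring opening from cycloaddition.
- Heating 11 alone in wet 1,4-dioxane (sealed tube, about 120 °C) lets water trap the vinylketene as (5S)-5-(tert-butyldimethylsilyloxy)-2-methyl-3-methylidenehexanoic acid F1 (C2 epimers, of no consequence).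
- 1-Chloro-N,N,2-trimethylprop-1-en-1-amine in CH2Cl2 at 0 °C converts it under neutral conditions into (5S)-5-(tert-butyldimethylsilyloxy)-2-methyl-3-methylidenehexanoyl chloride F2.
- Slow addition of Et3N to F2 and 15 in toluene (0 °C to room temperature) regenerates 16 by dehydrochlorination, and 15 captures it as 17.
- Brief warming to about 80 °C should then carry 17 through 18 and 19 to 20.

**Step 3.**
- Risk: β-elimination of the organolithium on local warming, proton abstraction from C4 of the vinylogous ester in place of carbonyl addition, or reduction of the enone by surplus arenide.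
- Fallback: it sets out from 7, rejoins at 11, and builds the four-membered ring on an alkyne that already contains the chain.
- 1-Propynyllithium 13 with BF3·OEt2 (THF, −78 °C) opens 7 at its CH2 terminus to give (S)-hex-4-yn-2-ol F3.
- TBSCl and imidazole give (S)-tert-butyl(hex-4-yn-2-yloxy)dimethylsilane F4.
- Trichloroacetyl chloride and Zn–Cu couple in Et2O–DME generate dichloroketene F5.
- Its [2+2] addition to F4 gives 4,4-dichloro-2-methyl-3-[(S)-2-(tert-butyldimethylsilyloxy)propyl]cyclobut-2-en-1-one F6, to be separated chromatographically from its regioisomer.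
- Zn dust, AcOH and TMEDA in EtOH remove both chlorines to give 11.
- This path replaces steps 1–4 at the price of a regiochemical separation.

**Step 11.**
- Risk: slow iminium formation at the doubly ortho-substituted aldehyde, aminolysis of the vinylogous ester by piperidine, or base-induced retro-oxa-Michael opening that erodes the (R)-centre.
- Fallback: it sets out from 28 and 21, rejoins at 30, and reverses the bond order so that C–O forms first and C=C second.
- Me3SnOH in 1,2-dichloroethane at 60 °C demethylates 28 to 2-[(2R)-2-methyl-4-oxo-3,4-dihydro-2H-pyran-6-yl]acetic acid F7.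
- Steglich esterification of the phenol of 21 (1-ethyl-3-(3-dimethylaminopropyl)carbodiimide, DMAP, CH2Cl2, 0 °C to room temperature) gives 3-[(S)-2-(tert-butyldimethylsilyloxy)propyl]-2-formyl-4,6-dimethyl-5-(triisopropylsiloxy)phenyl 2-[(2R)-2-methyl-4-oxo-3,4-dihydro-2H-pyran-6-yl]acetate F8.
- In F8 the aldehyde and the activated CH2 are held together, so a catalytic tertiary amine suffices for intramolecular Knoevenagel closure to 30.

**Further compounds**
F1 | step 6 | (5S)-5-(tert-butyldimethylsilyloxy)-2-methyl-3-methylidenehexanoic acid | OC(=O)C(C)C(=C)C[C@H](C)O[Si](C)(C)C(C)(C)C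
F2 | step 6 | (5S)-5-(tert-butyldimethylsilyloxy)-2-methyl-3-methylidenehexanoyl chloride | ClC(=O)C(C)C(=C)C[C@H](C)O[Si](C)(C)C(C)(C)C
F3 | step 3 | (S)-hex-4-yn-2-ol | CC#CC[C@H](C)O
F4 | step 3 | (S)-tert-butyl(hex-4-yn-2-yloxy)dimethylsilane | CC#CC[C@H](C)O[Si](C)(C)C(C)(C)C
F5 | step 3 | dichloroketene | ClC(Cl)=C=O
F6 | step 3 | 4,4-dichloro-2-methyl-3-[(S)-2-(tert-butyldimethylsilyloxy)propyl]cyclobut-2-en-1-one | O=C1C(C)=C(C[C@H](C)O[Si](C)(C)C(C)(C)C)C1(Cl)Cl
F7 | step 11 | 2-[(2R)-2-methyl-4-oxo-3,4-dihydro-2H-pyran-6-yl]acetic acid | OC(=O)CC1=CC(=O)C[C@@H](C)O1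
F8 | step 11 | 3-[(S)-2-(tert-butyldimethylsilyloxy)propyl]-2-formyl-4,6-dimethyl-5-(triisopropylsiloxy)phenyl 2-[(2R)-2-methyl-4-oxo-3,4-dihydro-2H-pyran-6-yl]acetate | O=Cc1c(OC(=O)CC2=CC(=O)C[C@@H](C)O2)c(C)c(O[Si](C(C)C)(C(C)C)C(C)C)c(C)c1C[C@H](C)O[Si](C)(C)C(C)(C)C
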